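A direct plan would treat the target as daidzein with the side chain added last.
Ring C would be closed by a carbene-catalysed intramolecular benzoin reaction of keto aldehyde A1 to the racemic 3-hydroxychromanone A2, which BBr3 would dehydrate and demethylate to 3'-bromodaidzein A3.
(R)-Citronellal A4 would be converted into alkyne A5 and, by trans-hydroboration, into the (Z)-alkenyl boronate A6; a final Suzuki coupling would join A3 and A6 at C3'–C1''.
Weak point, the benzoin closure with dehydration: it would build a carbinol stereocentre only to erase it, through a cation next to a carbonyl group under BBr3.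
Weak point, the aldehyde-to-alkyne elimination with a phosphazene base: it would make the only stereocentre propargylic and open it to alkyne–allene racemisation.
Weak point, the final coupling: it would have to carry a labile (Z)-alkenyl boronate onto an unprotected, electron-rich bromophenol, where protodeboronation and Z-to-E drift could not be corrected.

**Retrosynthetic overview**
Numbering: chromone O1–C8a, ring B C1'–C6', side chain C1''–C8'' counted from ring B.
The target would be cut at C2''–C3'': the (Z)-C1''=C2'' alkene on ring B carbon C3' and the allylic C3'' stereocentre would be assembled together by a Zweifel olefination of an (E)-2-arylethenyllithium with an (R)-configured secondary boronic ester, itself set by sparteine-controlled lithiation–borylation.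
The Z geometry would follow from anti-addition then anti-elimination on an easily made E-iodide, and C3'' would never be propargylic or exposed to strong base.
Ring C would be closed first, on ring A alone, by iodocyclisation of an enaminone (O1–C2 bond); ring B would be attached last through C3–C1' by a borylation/Suzuki sequence remote from the alkene.
No carbinol would be made and erased, and the 4'-OH would be freed by fluoride so that no acid meets the o-hydroxystyrene.

Key step: step 5

Remark: ethyl N,N-di(propan-2-yl)carbamate, (−)-sparteine, 5-bromo-2-methylpent-2-ene, 5-chloro-2-hydroxybenzaldehyde and 1-(2-hydroxy-4-methoxyphenyl)ethan-1-one are taken as commercial; TIPS stands for tri(propan-2-yl)silyl.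

Step 1
Reactants: 1 5-bromo-2-methylpent-2-ene
Product: 3 4,4,5,5-tetramethyl-2-(4-methylpent-3-en-1-yl)-1,3,2-dioxaborolane, via Grignard reagent 2 (not isolated)
Conditions: Mg turnings (1.2 equiv), THF, rt → 40 °C; then i-PrOBpin (1.1 equiv), −78 °C → rt; aqueous work-up
Reagents that add atoms: 2-isopropoxy-4,4,5,5-tetramethyl-1,3,2-dioxaborolane, CC(C)OB1OC(C)(C)C(C)(C)O1
Why: Grignard formation followed by substitution of isopropoxide at boron should give the primary boronic ester, the homoallylic Grignard reagent keeping its skeleton because its cyclopropylcarbinyl shuttle is degenerate; no stereocentre is involved.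

Step 2
Reactants: 4 ethyl N,N-di(propan-2-yl)carbamate; 3 4,4,5,5-tetramethyl-2-(4-methylpent-3-en-1-yl)-1,3,2-dioxaborolane
Product: 7 4,4,5,5-tetramethyl-2-[(2R)-6-methylhept-5-en-2-yl]-1,3,2-dioxaborolane, via lithiated carbamate 5 (not isolated), via boronate complex 6 (not isolated)
Conditions: 4 (1.3 equiv), s-BuLi (1.25 equiv), (−)-sparteine (1.3 equiv), Et2O, −78 °C, 5 h; 3 (1.0 equiv), −78 °C, 1 h; MgBr2·OEt2 (1.5 equiv), then reflux, 16 h
Reagents that add atoms: none
Why: Lithiation–borylation: (−)-sparteine-complexed s-BuLi removes the pro-S hydrogen of 4 to give the configurationally stable carbenoid 5, boron of 3 is taken up with retention (6), and on warming with MgBr2 the 4-methylpent-3-enyl group migrates with inversion and expels the carbamate, so the future C3'' is set as (R) under reagent control.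

Step 3
Reactants: 8 5-chloro-2-hydroxybenzaldehyde
Product: 9 5-chloro-2-{[tri(propan-2-yl)silyl]oxy}benzaldehyde
Conditions: TIPSCl (1.2 equiv), imidazole (2.5 equiv), DMF, rt
Reagents that add atoms: chlorotri(propan-2-yl)silane, CC(C)[Si](Cl)(C(C)C)C(C)C
Why: Standard phenol silylation; the bulky TIPS ether is chosen because it should survive t-BuLi at −78 °C, brief cold methoxide and the palladium step, and leaves at the end with fluoride.

Step 4
Reactants: 9 5-chloro-2-{[tri(propan-2-yl)silyl]oxy}benzaldehyde
Product: 10 {4-chloro-2-[(E)-2-iodoethenyl]phenoxy}tri(propan-2-yl)silane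
Conditions: CHI3 (2 equiv), CrCl2 (6 equiv), 1,4-dioxane/THF 6:1, 0 °C → rt, dark
Reagents that add atoms: iodoform, IC(I)I
Why: Takai olefination, in which the geminal dichromium species formed from CHI3 and CrCl2 adds to the aldehyde and eliminates to the (E)-iodoalkene under steric control, while the aryl chloride and the silyl ether are inert to divalent chromium.

Step 5
Reactants: 10 {4-chloro-2-[(E)-2-iodoethenyl]phenoxy}tri(propan-2-yl)silane; 7 4,4,5,5-tetramethyl-2-[(2R)-6-methylhept-5-en-2-yl]-1,3,2-dioxaborolane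
Product: 14 {4-chloro-2-[(1Z,3R)-3,7-dimethylocta-1,6-dien-1-yl]phenoxy}tri(propan-2-yl)silane, via alkenyllithium 11 (not isolated), via boronate complex 12 (not isolated), via β-iodoboronic ester 13 (not isolated)
Conditions: 10 (1.15 equiv), t-BuLi (2.3 equiv), THF, −78 °C, 30 min; 7 (1.0 equiv), −78 °C, 30 min; I2 (1.3 equiv) in MeOH, −78 °C, 20 min; NaOMe (3 equiv) in MeOH, −78 → 0 °C; aq. Na2S2O3
Reagents that add atoms: none
Why: Iodine–lithium exchange with retention gives (E)-alkenyllithium 11, which adds to boron of 7 to form boronate complex 12; iodine attacks C1'' of its alkene while the secondary alkyl group shifts from boron to C2'' anti to the iodonium bridge (13), and methoxide on boron then triggers anti-periplanar loss of boron and iodide. This is the Zweifel olefination of an enantioenriched secondary boronic ester, a stereospecific 1,2-metallate rearrangement with close precedent for (E)-alkenyllithium partners. No ring is closed: the step forms the C2''–C3'' bond and the C1''=C2'' double bond, which together are the whole side-chain problem. No stereocentre is created; C3'' keeps the (R) configuration of 7 because the migrating carbon shifts with retention, and the Z geometry is fixed by anti addition followed by anti elimination acting on the E-configured precursor. The step needs exchange at the alkenyl iodide only (aryl chloride and silyl ether are inert to t-BuLi at −78 °C), attack of iodine on the electron-rich boronate alkene and not on the trisubstituted C6''=C7'' alkene (secured by the far higher nucleophilicity of 12 at −78 °C and near-stoichiometric I2), and migration of carbon only (the pinacol oxygens do not migrate).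

Step 6
Reactants: 15 1-(2-hydroxy-4-methoxyphenyl)ethan-1-one
Product: 17 3-iodo-7-methoxy-4H-chromen-4-one, via enaminone 16 (not isolated)
Conditions: DMF-DMA (2 equiv), toluene, 95 °C; evaporate; I2 (1.5 equiv), CHCl3, rt; aq. Na2S2O3
Reagents that add atoms: N,N-dimethylformamide dimethyl acetal, COC(OC)N(C)C; iodine, [I][I]
Why: Condensation of the methyl ketone with DMF-DMA gives enaminone 16, and iodine then iodinates its α-carbon and induces 6-endo attack of the phenol oxygen with loss of dimethylamine (iodocyclisation of an o-hydroxyaryl enaminone), which closes ring C on ring A alone through O1–C2 and leaves C3 armed with iodine.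

Step 7
Reactants: 17 3-iodo-7-methoxy-4H-chromen-4-one
Product: 18 7-hydroxy-3-iodo-4H-chromen-4-one
Conditions: BBr3 (3 equiv), CH2Cl2, −78 °C → rt; then H2O
Reagents that add atoms: none
Why: Lewis acid cleavage of the aryl methyl ether at a stage where nothing sensitive is present, so that O7 needs no protecting group in the endgame.

Step 8
Reactants: 14 {4-chloro-2-[(1Z,3R)-3,7-dimethylocta-1,6-dien-1-yl]phenoxy}tri(propan-2-yl)silane; 18 7-hydroxy-3-iodo-4H-chromen-4-one
Product: 20 3-(3-[(1Z,3R)-3,7-dimethylocta-1,6-dien-1-yl]-4-{[tri(propan-2-yl)silyl]oxy}phenyl)-7-hydroxy-4H-chromen-4-one, via aryl boronate 19 (not isolated)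
Conditions: 14 (1.1 equiv), B2pin2 (1.15 equiv), Pd2(dba)3 (1.5 mol %), XPhos (6 mol %), KOAc (3 equiv), 1,4-dioxane, 90–100 °C; then 18 (1.0 equiv), aq. K3PO4 (4 equiv), 70 °C; aq. NH4Cl to pH 6
Reagents that add atoms: none
Why: One-pot Miyaura borylation and Suzuki–Miyaura coupling: the bulky biarylphosphine lets zerovalent palladium insert into the electron-rich C–Cl bond, acetate-assisted transmetalation with B2pin2 gives 19, and after addition of base and 18 the same catalyst joins C1' to C3 of the chromone, so neither the alkene nor C3'' takes part in any bond-forming event and the 7-OH is carried as its phenoxide.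

Step 9
Reactants: 20 3-(3-[(1Z,3R)-3,7-dimethylocta-1,6-dien-1-yl]-4-{[tri(propan-2-yl)silyl]oxy}phenyl)-7-hydroxy-4H-chromen-4-one
Product: 21 7-hydroxy-3-{4-hydroxy-3-[(1Z,3R)-3,7-dimethylocta-1,6-dien-1-yl]phenyl}-4H-chromen-4-one (target)
Conditions: TBAF (1.2 equiv), AcOH (1.2 equiv), THF, 0 °C
Reagents that add atoms: none
Why: Fluoride-induced cleavage of the Si–O bond buffered with acetic acid should free the 4'-OH under near-neutral conditions, which avoids protonation of the o-hydroxystyrene to a quinone-methide-like cation and so keeps the Z geometry and the (R) centre.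

**Compound list**
1 | 5-bromo-2-methylpent-2-ene | CC(C)=CCCBr | starting material
2 | (4-methylpent-3-en-1-yl)magnesium bromide | CC(C)=CCC[Mg]Br | intermediate
3 | 4,4,5,5-tetramethyl-2-(4-methylpent-3-en-1-yl)-1,3,2-dioxaborolane | CC(C)=CCCB1OC(C)(C)C(C)(C)O1 | intermediate
4 | ethyl N,N-di(propan-2-yl)carbamate | CCOC(=O)N(C(C)C)C(C)C | starting material
5 | (1S)-1-lithioethyl N,N-di(propan-2-yl)carbamate, (−)-sparteine complex (ligand not drawn) | C[C@H]([Li])OC(=O)N(C(C)C)C(C)C | intermediate
6 | lithium [(1S)-1-{[di(propan-2-yl)carbamoyl]oxy}ethyl](4-methylpent-3-en-1-yl)(pinacolato)borate | [Li+].C[C@@H](OC(=O)N(C(C)C)C(C)C)[B-]1(CCC=C(C)C)OC(C)(C)C(C)(C)O1 | intermediate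
7 | 4,4,5,5-tetramethyl-2-[(2R)-6-methylhept-5-en-2-yl]-1,3,2-dioxaborolane | CC(C)=CCC[C@@H](C)B1OC(C)(C)C(C)(C)O1 | intermediate
8 | 5-chloro-2-hydroxybenzaldehyde | O=Cc1cc(Cl)ccc1O | starting material
9 | 5-chloro-2-{[tri(propan-2-yl)silyl]oxy}benzaldehyde | O=Cc1cc(Cl)ccc1O[Si](C(C)C)(C(C)C)C(C)C | intermediate
10 | {4-chloro-2-[(E)-2-iodoethenyl]phenoxy}tri(propan-2-yl)silane | I/C=C/c1cc(Cl)ccc1O[Si](C(C)C)(C(C)C)C(C)C | intermediate
11 | [(E)-2-(5-chloro-2-{[tri(propan-2-yl)silyl]oxy}phenyl)ethenyl]lithium | [Li]/C=C/c1cc(Cl)ccc1O[Si](C(C)C)(C(C)C)C(C)C | intermediate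
12 | lithium [(E)-2-(5-chloro-2-{[tri(propan-2-yl)silyl]oxy}phenyl)ethenyl][(2R)-6-methylhept-5-en-2-yl](pinacolato)borate | [Li+].CC(C)=CCC[C@@H](C)[B-]1(/C=C/c2cc(Cl)ccc2O[Si](C(C)C)(C(C)C)C(C)C)OC(C)(C)C(C)(C)O1 | intermediate
13 | β-iodoboronic ester from anti addition of iodine (C1'') and the migrating group (C2''), (3R); two diastereomers that differ at C1'' and C2'' together, one drawn | CC(C)[Si](Oc1ccc(Cl)cc1[C@H](I)[C@@H](B1OC(C)(C)C(C)(C)O1)[C@H](C)CCC=C(C)C)(C(C)C)C(C)C | intermediate
14 | {4-chloro-2-[(1Z,3R)-3,7-dimethylocta-1,6-dien-1-yl]phenoxy}tri(propan-2-yl)silane | CC(C)=CCC[C@@H](C)/C=C\c1cc(Cl)ccc1O[Si](C(C)C)(C(C)C)C(C)C | intermediate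
15 | 1-(2-hydroxy-4-methoxyphenyl)ethan-1-one | CC(=O)c1ccc(OC)cc1O | starting material
16 | (E)-3-(dimethylamino)-1-(2-hydroxy-4-methoxyphenyl)prop-2-en-1-one | CN(C)/C=C/C(=O)c1ccc(OC)cc1O | intermediate
17 | 3-iodo-7-methoxy-4H-chromen-4-one | COc1ccc2c(c1)occ(I)c2=O | intermediate
18 | 7-hydroxy-3-iodo-4H-chromen-4-one | Oc1ccc2c(c1)occ(I)c2=O | intermediate
19 | {2-[(1Z,3R)-3,7-dimethylocta-1,6-dien-1-yl]-4-(4,4,5,5-tetramethyl-1,3,2-dioxaborolan-2-yl)phenoxy}tri(propan-2-yl)silane | CC(C)=CCC[C@@H](C)/C=C\c1cc(B2OC(C)(C)C(C)(C)O2)ccc1O[Si](C(C)C)(C(C)C)C(C)C | intermediate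
20 | 3-(3-[(1Z,3R)-3,7-dimethylocta-1,6-dien-1-yl]-4-{[tri(propan-2-yl)silyl]oxy}phenyl)-7-hydroxy-4H-chromen-4-one | CC(C)=CCC[C@@H](C)/C=C\c1cc(-c2coc3cc(O)ccc3c2=O)ccc1O[Si](C(C)C)(C(C)C)C(C)C | intermediate
21 | 7-hydroxy-3-{4-hydroxy-3-[(1Z,3R)-3,7-dimethylocta-1,6-dien-1-yl]phenyl}-4H-chromen-4-one | CC(C)=CCC[C@@H](C)/C=C\c1cc(-c2coc3cc(O)ccc3c2=O)ccc1O | target

**Step count**
Total: 9 steps. Longest linear sequence: 5 steps (8 → 9 → 10 → 14 → 20 → 21, and equally 1 → 3 → 7 → 14 → 20 → 21).

**Steps most likely to fail**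

Step 5. The geometry could erode if the benzylic iodide of 13 ionised or exchanged before the anti-elimination; iodine could also add to the remote alkene, or methoxide could begin to remove the silyl group. The fallback would set the geometry by syn-addition of hydrogen instead. Setting out from 7, a deborylative alkynylation (1-bromoethenyllithium from vinyl bromide and LDA, then I2/MeOH and NaOMe) would give (3R)-2-bromo-3,7-dimethylocta-1,6-diene F1, which TBAF in DMF would dehydrobrominate to (3R)-3,7-dimethyloct-6-en-1-yne F2 without a strong amide base near the stereocentre. 4-Chloro-2-iodophenol F3 would be silylated (TIPSCl, imidazole) to (4-chloro-2-iodophenoxy)tri(propan-2-yl)silane F4. Sonogashira coupling of F2 and F4 (Pd(PPh3)2Cl2, CuI, Et3N), selective for the iodide, would give {4-chloro-2-[(3R)-3,7-dimethyloct-6-en-1-yn-1-yl]phenoxy}tri(propan-2-yl)silane F5. Semihydrogenation (H2, Pd/CaCO3 poisoned with Pb(OAc)2, quinoline) would return 14.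

Step 8. A palladium hydride formed at the temperature needed to activate the aryl chloride could cause Z-to-E drift; protodeboronation of 19 or hydroxide opening of the pyranone are further risks. The fallback would make the aryl–boron bond by halogen–lithium exchange at low temperature and would set out from 7. 5-Bromo-2-hydroxybenzaldehyde F6 would be carried through the operations of steps 3 and 4 to 5-bromo-2-{[tri(propan-2-yl)silyl]oxy}benzaldehyde F7 and {4-bromo-2-[(E)-2-iodoethenyl]phenoxy}tri(propan-2-yl)silane F8. Iodine–lithium exchange with n-BuLi (1.0 equiv, −100 °C), which should leave the aryl bromide alone, and the sequence of step 5 with 7 would give {4-bromo-2-[(1Z,3R)-3,7-dimethylocta-1,6-dien-1-yl]phenoxy}tri(propan-2-yl)silane F9. Bromine–lithium exchange (n-BuLi, −78 °C) and B(Oi-Pr)3 would give the lithium triisopropyl arylborate F10. This would couple with 18 at 40 °C (Pd(OAc)2, XPhos, aq. K3PO4, THF) and return to the route at 20.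

Step 4. Incomplete E selectivity in the chromium-mediated olefination would be passed on as E-alkene after step 5. The fallback would set out from 9: one-carbon homologation with lithiated TMSCHN2 (Colvin rearrangement) would give (4-chloro-2-ethynylphenoxy)tri(propan-2-yl)silane F11. syn-Hydrozirconation with Cp2Zr(H)Cl followed by iodine would return 10 as the E isomer only.

**Further compounds**
F1 | step 5 | (3R)-2-bromo-3,7-dimethylocta-1,6-diene | CC(C)=CCC[C@@H](C)C(Br)=C
F2 | step 5 | (3R)-3,7-dimethyloct-6-en-1-yne | CC(C)=CCC[C@@H](C)C#C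
F3 | step 5 | 4-chloro-2-iodophenol | Oc1ccc(Cl)cc1I
F4 | step 5 | (4-chloro-2-iodophenoxy)tri(propan-2-yl)silane | CC(C)[Si](Oc1ccc(Cl)cc1I)(C(C)C)C(C)C
F5 | step 5 | {4-chloro-2-[(3R)-3,7-dimethyloct-6-en-1-yn-1-yl]phenoxy}tri(propan-2-yl)silane | CC(C)=CCC[C@@H](C)C#Cc1cc(Cl)ccc1O[Si](C(C)C)(C(C)C)C(C)C
F6 | step 8 | 5-bromo-2-hydroxybenzaldehyde | O=Cc1cc(Br)ccc1O
F7 | step 8 | 5-bromo-2-{[tri(propan-2-yl)silyl]oxy}benzaldehyde | O=Cc1cc(Br)ccc1O[Si](C(C)C)(C(C)C)C(C)C
F8 | step 8 | {4-bromo-2-[(E)-2-iodoethenyl]phenoxy}tri(propan-2-yl)silane | I/C=C/c1cc(Br)ccc1O[Si](C(C)C)(C(C)C)C(C)C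
F9 | step 8 | {4-bromo-2-[(1Z,3R)-3,7-dimethylocta-1,6-dien-1-yl]phenoxy}tri(propan-2-yl)silane | CC(C)=CCC[C@@H](C)/C=C\c1cc(Br)ccc1O[Si](C(C)C)(C(C)C)C(C)C
F10 | step 8 | lithium {3-[(1Z,3R)-3,7-dimethylocta-1,6-dien-1-yl]-4-{[tri(propan-2-yl)silyl]oxy}phenyl}tri(propan-2-yloxy)borate | [Li+].CC(C)O[B-](OC(C)C)(OC(C)C)c1ccc(O[Si](C(C)C)(C(C)C)C(C)C)c(/C=C\[C@H](C)CCC=C(C)C)c1
F11 | step 4 | (4-chloro-2-ethynylphenoxy)tri(propan-2-yl)silane | C#Cc1cc(Cl)ccc1O[Si](C(C)C)(C(C)C)C(C)C
A1 | direct plan | 2-[2-(3-bromo-4-methoxyphenyl)-2-oxoethoxy]-4-methoxybenzaldehyde | O=Cc1ccc(OC)cc1OCC(=O)c1ccc(OC)c(Br)c1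
A2 | direct plan | (±)-3-(3-bromo-4-methoxyphenyl)-3-hydroxy-7-methoxychroman-4-one | COc1ccc2c(c1)OCC(O)(c1ccc(OC)c(Br)c1)C2=O
A3 | direct plan | 3-(3-bromo-4-hydroxyphenyl)-7-hydroxy-4H-chromen-4-one | Oc1ccc2c(c1)occ(-c1ccc(O)c(Br)c1)c2=O
A4 | direct plan | (3R)-3,7-dimethyloct-6-enal | CC(C)=CCC[C@@H](C)CC=O
A5 | direct plan | (3R)-3,7-dimethyloct-6-en-1-yne | CC(C)=CCC[C@@H](C)C#C
A6 | direct plan | 2-[(1Z,3R)-3,7-dimethylocta-1,6-dien-1-yl]-4,4,5,5-tetramethyl-1,3,2-dioxaborolane | CC(C)=CCC[C@@H](C)/C=C\B1OC(C)(C)C(C)(C)O1
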